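**The pitfall.** A share of Z read early need not hold at a later reading. In the noon run Z reads 8% at 15.0 s but 4% at 25.0 s, so Z behaves as a stock that is filled and drained. We therefore count its halvings.

| flask | Q | temperature | remark | time |
|---|---|---|---|---|
| midnight | 0.27 M | 65 °C | run made earlier |  |
| noon | 1.1 M | 100 °C | run made earlier |  |
| west | 0.53 M | 70 °C |  | 3.0 min |
| north-west | 0.53 M | 90 °C |  | 3.0 min |
| north-east | 0.53 M | 130 °C |  | 3.0 min |
| south | 0.53 M | 110 °C |  | 3.0 min |

| run | time / s | Z / % | L / % | J / % |
|---|---|---|---|---|
| midnight | 15.0 | 4 | 8 | 0 |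
| midnight | 30.0 | 4 | 5 | 3 |
| midnight | 50.0 | 6 | 9 | 2 |
| midnight | 60.0 | 6 | 10 | 2 |
| midnight | 80.0 | 8 | 8 | 0 |
| midnight | 90.0 | 10 | 11 | 3 |
| midnight | 120 | 10 | 12 | 1 |
| noon | 10.0 | 7 | 17 | 6 |
| noon | 12.0 | 14 | 19 | 6 |
| noon | 15.0 | 8 | 23 | 10 |
| noon | 20.0 | 7 | 19 | 9 |
| noon | 25.0 | 4 | 22 | 9 |

(scatter of a reading: 2 percentage points)

* which flask leads in share of Z in all that became Z or L or J or D or E ("all alike" within 1.5 percentage points) (west / north-west / north-east / south / all alike)
* share of Z in all that became Z or L or J or D or E, west
* share of Z in all that became Z or L or J or D or E, north-west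
* share of Z in all that became Z or L or J or D or E, north-east
* share of Z in all that became Z or L or J or D or E, south

- in percentages every species weighs as the Q in it: one L or D counts as two
- in percentages every species weighs as the Q in it: one J counts as three

**First instants.** Q turns into Z and L side by side. At midnight, the cool run, the last reading at 120 s shows Z 10% beside L 12%, and Z has been climbing through the run. At that heat the stock is still filling.

**The middle.** The two noon readings, with their scatter, give 10.0 s, the noon half-life of Z, the time in which the standing Z halves. At that pace 3.0 min holds 18.0 halvings. The products seen at noon at 25.0 s add up to 35.0% of the charge, and D and E go unread, so on a first-order count Q has a half-life of at most 40.2 s there. That figure is a ceiling, so it doesn't tell us whether Q or Z goes down faster at noon.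

**The end.** Z is an intermediate fed by Q, so for our estimate we count with the ceiling on Q, the slower of our two paces. Starting from 4% at 25.0 s, the 3.85 halvings at that pace before 3.0 min bring Z to an estimated 0.277%. Our own reckoning puts north-east and south, both hotter than noon, at about that share or below. West, the coolest flask, should lead, with north-west between.

**The forecast.** It names west with 20%, then 8% for north-west, 2% for north-east and 4% for south, holding that “the hotter flasks should lose most of their Z, while the coolest keeps the most”, and its two hot values stand above ours.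

**The result.** The leader is west at 13.1%, with north-west at 1.09%, north-east at 0% and south at 0%.

    Q + L → J (k = 0.0100 L mol⁻¹ s⁻¹, Ea = 58.0 kJ mol⁻¹)
    Z → E (k = 0.00530 s⁻¹, Ea = 97.0 kJ mol⁻¹)
    2 Q → L (k = 0.00440 L mol⁻¹ s⁻¹, Ea = 60.0 kJ mol⁻¹)
    Q + Z → D (k = 0.0260 L mol⁻¹ s⁻¹, Ea = 79.0 kJ mol⁻¹)
    Q → Z (k = 0.00260 s⁻¹, Ea = 101 kJ mol⁻¹)
    (constants at 70 °C)

**The count.** In north-west, from 1.50 min to 3.00 min, Q falls from 6.66% to 0.943% and Z from 5.59% to 1.08%. That is 2.82 halvings of Q beside 2.38 of Z. Z in north-west thus halves every 37.9 s, slower than the noon half-life of 10.0 s. South, 9.00 noon half-lives after its start, holds Q 0% and Z 0% at 1.50 min.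

All runs are calculated for an exercise, noise included.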